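**Retrosynthetic overview** (labdane numbering: decalin C1–C10, side chain C11–C16, C17 on C8, C18/C19 on C4, C20 on C10)

1. Target 27 ⇐ spiro-hydroxy ether 26 (dehydration) ⇐ dihydrofuran 24 (asymmetric epoxidation, 5-exo etherification) ⇐ diene 23 (RCM) ⇐ spiro-oxirane 18 at C9 ⇐ trans-6β-hydroxy-9-ketone 16.
2. 16 ⇐ trans-dione 15 ⇐ cis-fused 6-methoxy-9-decalone 11; C5 is inverted through the C6 ketone and the C8 methyl comes from enolate alkylation.
3. 11 ⇐ pinacol-terminated Prins cyclisation of cycloheptenyl silyl ether 8: C5 attacks the C6 oxocarbenium carbon (ring B closes), then C1 shifts from C9 to C10, so the seven-membered carbocycle (C9, C10, C5, C4, C3, C2, C1) contracts to six-membered ring A and C9 becomes the ketone.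
4. Enabling feature: C9 bears oxygen, is bonded to the quaternary methyl-bearing C10, and lies 1,4 to the C6 oxygen; C9 can therefore be the carbinol of a 2-methylcyclohept-2-enol (alkene C10=C5) and C6 the acetal carbon of a three-carbon tether on C9.
5. 8 ⇐ enantioselective 1,2-addition of a functionalised alkylzinc to cycloheptenone 3 ⇐ one-carbon ring expansion of cyclohexenone 1. Ring order: seven-membered carbocycle; rings B and A together (key step); spiro-oxirane; dihydrofuran; tetrahydrofuran.

Key step: step 5

Remark 1: 2,4,4-trimethylcyclohex-2-en-1-one (1) is taken as commercially available; otherwise it is one step from isobutyraldehyde and ethyl vinyl ketone. 3-Bromo-1,1-dimethoxypropane (4) is commercially available.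
Remark 2: the facial sense of the two catalyst-controlled steps (3 and 16) is assumed by analogy with 2-methylcycloalkenones and 1-substituted cycloalkenes; the ligand or ketone enantiomer is chosen accordingly.
Remark 3: in 11–14 the C6 (and C8) centres are epimer mixtures that converge in step 8, so they are left undefined in the SMILES.

**Step 1**
Reactants: 1 2,4,4-trimethylcyclohex-2-en-1-one
Product: 3 2,4,4-trimethylcyclohept-2-en-1-one, via α-silyl ketone 2 (not isolated)
Conditions: TMSCHN2, AlMe3, CH2Cl2, −78 to 0 °C; then K2CO3, MeOH, rt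
Reagents that add atoms: (trimethylsilyl)diazomethane, C[Si](C)(C)C=[N+]=[N-]
Why: Lewis-acid-promoted diazoalkane homologation (Tiffeneau–Demjanov-type ring expansion) in which the saturated α′-carbon should migrate in preference to the alkenyl carbon, keeping the enone conjugated; the C–Si bond of 2 is cleaved by methanolysis.

**Step 2**
Reactants: 4 3-bromo-1,1-dimethoxypropane
Product: 6 (3,3-dimethoxypropyl)[(trimethylsilyl)methyl]zinc, via alkylzinc bromide 5 (not isolated)
Conditions: Zn dust (activated with BrCH2CH2Br and TMSCl, cat.), LiCl, THF, 50 °C; then Me3SiCH2Li (pentane), −78 °C to rt; solvent exchanged to toluene/hexane, lithium salts filtered off under argon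
Reagents that add atoms: zinc, [Zn]; (trimethylsilyl)methyllithium, C[Si](C)(C)C[Li]
Why: LiCl-assisted oxidative insertion of zinc into the primary C–Br bond (the acetal is inert and sits γ to zinc, so no β-elimination is possible) followed by transmetalation with the silylmethyllithium, the standard entry to mixed alkyl(silylmethyl)zinc reagents that carry one transferable functionalised alkyl group.

**Step 3**
Reactants: 3 2,4,4-trimethylcyclohept-2-en-1-one; 6 (3,3-dimethoxypropyl)[(trimethylsilyl)methyl]zinc
Product: 7 (S)-1-(3,3-dimethoxypropyl)-2,4,4-trimethylcyclohept-2-en-1-ol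
Conditions: 6 (1.6 equiv), Ti(OiPr)4 (1.2 equiv), bis(hydroxycamphorsulfonamide) ligand of trans-cyclohexane-1,2-diamine (10 mol %, enantiomer giving the (S)-alcohol), toluene/hexane, rt; aq NH4Cl
Reagents that add atoms: none
Why: titanium-catalysed enantioselective 1,2-addition of an alkylzinc to an α-substituted cyclic enone (closely precedented for 2-methylcycloalkenones), in which the (trimethylsilyl)methyl group is a non-transferable ligand on zinc (as established for mixed alkylzincs in titanium-catalysed carbonyl additions) so that only the functionalised alkyl group is delivered; the chiral titanium complex differentiates the carbonyl faces because the methyl-bearing alkene carbon and the α′-CH2 differ in size, and this sets the (S)-carbinol.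

**Step 4**
Reactants: 7 (S)-1-(3,3-dimethoxypropyl)-2,4,4-trimethylcyclohept-2-en-1-ol
Product: 8 trimethylsilyl ether of 7
Conditions: 1-(trimethylsilyl)imidazole, CH2Cl2, rt
Reagents that add atoms: 1-(trimethylsilyl)imidazole, C[Si](C)(C)n1ccnc1
Why: neutral silylation of a tertiary alcohol; the silyl ether blocks cyclic acetal formation and serves as the leaving group on oxygen in the pinacol step.

**Step 5**
Reactants: 8 trimethylsilyl ether of 7
Product: 11 cis-fused 6-methoxy-4,4,10-trimethyl-9-decalone (4aR,8aS), via oxocarbenium ion 9 (not isolated), via bridged C10 cation 10 (not isolated)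
Conditions: SnCl4 (1.5 equiv), CH2Cl2, −78 to −20 °C; aq NaHCO3
Reagents that add atoms: none
Why: Proposed new method: SnCl4 should ionise the dimethyl acetal to oxocarbenium ion 9, the C10=C5 alkene attacks C6 through C5 (Markovnikov) to give the bicyclo[4.3.1]decyl cation 10 with the charge on C10 next to the silyloxy-bearing C9, and a pinacol 1,2-shift of C1 from C9 to C10 then contracts the seven-membered carbocycle to six-membered ring A while C9 becomes the ketone and the silyl group leaves as MeOSiMe3. The closest known reaction type is the pinacol-terminated Prins cyclisation of alkenyl-carbinol silyl ethers carrying a tethered acetal (ring-enlarging carbocycle annulations); new here is that alkene and carbinol lie in the same ring and the tether sits on the carbinol carbon, so the cation is bridged and the shift is ring-contracting. Ring B closes by 6-endo-trig attack of C5 on the oxocarbenium carbon, whereas ring A is not closed but arises from the seven-membered ring by the 1,2-alkyl shift. C10 is controlled by the C9 carbinol configuration, since the tether reaches C5 on the face where it sits and C1 migrates to the opposite face of C10 (net anti addition across C10=C5), transferring (S)-C9 into (S)-C10; C5 is thereby formed cis to the C10 methyl and is corrected in step 8, and C6 is left uncontrolled because it is oxidised later. The selectivity needed is migration of the C9–C1 bond and not of C9–C8 (which would give a hydroazulenone): C9–C1 is antiperiplanar to the forming C5–C6 bond, its shift contracts a seven- to a six-membered ring whereas the C8 shift would contract the new six- to a five-membered ring, and C8 is kept as an unsubstituted CH2 (its methyl is added in step 6) so that it has no higher migratory aptitude.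

**Step 6**
Reactants: 11 cis-fused 6-methoxy-4,4,10-trimethyl-9-decalone
Product: 12 8-methyl derivative of 11 (C8 epimers)
Conditions: LDA, THF, −78 °C; MeI, −78 to 0 °C
Reagents that add atoms: iodomethane, CI
Why: kinetic enolate alkylation; C8 is the only enolisable position of the C9 ketone because C10 is quaternary, and the C8 configuration is equilibrated in step 8.

**Step 7**
Reactants: 12 8-methyl derivative of 11
Product: 13 cis-fused 6-hydroxy-4,4,8,10-tetramethyl-9-decalone
Conditions: BBr3, CH2Cl2, −78 to 0 °C; aq NaHCO3
Reagents that add atoms: none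
Why: Lewis-acid O-demethylation (bromide attacks the methyl group of the boron-complexed ether by SN2); the ketone should tolerate the low temperature.

**Step 8**
Reactants: 13 cis-fused 6-hydroxy-4,4,8,10-tetramethyl-9-decalone
Product: 15 (2R,4aS,8aS)-2,5,5,8a-tetramethylhexahydronaphthalene-1,4(2H,4aH)-dione (trans-fused 6,9-dione with 8α-methyl), via cis-fused dione 14 (not isolated)
Conditions: Dess–Martin periodinane, NaHCO3, CH2Cl2, rt; then NaOMe (cat.), MeOH, rt to 50 °C
Reagents that add atoms: none
Why: Dess–Martin oxidation followed by base-mediated enolisation, which should equilibrate C5 (α to the C6 ketone) to the trans ring junction and C8 (α to the C9 ketone) to the equatorial 8α-methyl epimer, the latter avoiding a 1,3-diaxial contact with the C10 methyl (thermodynamic control).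

**Step 9**
Reactants: 15 trans-fused 6,9-dione
Product: 16 (2R,4R,4aS,8aS)-4-hydroxy-2,5,5,8a-tetramethyloctahydronaphthalen-1(2H)-one (6β-hydroxy-9-ketone)
Conditions: NaBH4, MeOH/CH2Cl2, −40 to −20 °C
Reagents that add atoms: none
Why: chemo- and stereoselective hydride reduction; the C9 carbonyl is flanked by a quaternary and a tertiary carbon and should react far more slowly, and hydride attacks C6 from the α face because the β face is blocked by the syn-axial C10 and 4β methyls, giving the axial 6β-alcohol.

**Step 10**
Reactants: 16 6β-hydroxy-9-ketone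
Product: 17 (1R,3R,4aS,8aS)-3,4a,8,8-tetramethyl-4-methylidenedecahydronaphthalen-1-ol (6β-hydroxy-9-methylidene compound)
Conditions: Ph3PCH3Br, KOtBu (excess), toluene, 100 °C
Reagents that add atoms: methyltriphenylphosphonium bromide, C[P+](c1ccccc1)(c1ccccc1)c1ccccc1.[Br-]
Why: Wittig methylenation of a hindered ketone under forcing conditions; the 6β-alkoxide is a spectator and any enolisation only returns the thermodynamic 8α-methyl epimer.

**Step 11**
Reactants: 17 6β-hydroxy-9-methylidene compound
Product: 18 6β-hydroxy-9α,11-spiro-oxirane (5S,6R,8R,9R,10S)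
Conditions: mCPBA, NaHCO3, CH2Cl2, 0 °C
Reagents that add atoms: 3-chloroperbenzoic acid, O=C(OO)c1cccc(Cl)c1
Why: Prilezhaev epoxidation from the α face, anti to the axial C10 methyl that shields the β face of the exocyclic alkene; this places the oxirane oxygen α on C9 and the CH2 (C11) β.

**Step 12**
Reactants: 18 6β-hydroxy-9α,11-spiro-oxirane; 19 2-methylprop-2-en-1-ol
Product: 21 6β,9α-dihydroxy-9β-[3-(hydroxymethyl)but-3-en-1-yl] triol, via dilithio dianion 20 (not isolated)
Conditions: 19, nBuLi (2 equiv), TMEDA, Et2O/hexane, 0 °C to rt; then 18, THF, 0 °C to rt; H2O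
Reagents that add atoms: none
Why: SN2 opening of the oxirane at its CH2 carbon (C11) by the allylic carbanion of the methallyl alcohol dianion, whose allyl termini are equivalent so no regiochemical question arises; the C9–O bond is untouched, so the 9α-oxygen configuration is kept.

**Step 13**
Reactants: 21 triol
Product: 22 allyl ether of the primary alcohol of 21
Conditions: NaH (1.05 equiv), allyl bromide, Bu4NI (cat.), THF, 0 °C
Reagents that add atoms: allyl bromide, C=CCBr
Why: Williamson etherification; the primary allylic alkoxide should be alkylated selectively because the axial 6β-hydroxyl and the tertiary 9-hydroxyl are strongly hindered.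

**Step 14**
Reactants: 22 allyl ether
Product: 23 6β-acetate of 22
Conditions: Ac2O, DMAP, pyridine, 50 °C
Reagents that add atoms: acetic anhydride, CC(=O)OC(C)=O
Why: DMAP-catalysed acylation of the secondary 6β-alcohol; the tertiary 9α-alcohol, flanked by two fully substituted carbons, should not react.

**Step 15**
Reactants: 23 6β-acetate of 22
Product: 24 6β-acetoxy-9α-hydroxy-9β-[2-(2,5-dihydrofuran-3-yl)ethyl] compound
Conditions: second-generation Grubbs catalyst (5 mol %), CH2Cl2, 40 °C
Reagents that add atoms: none
Why: ring-closing metathesis of a 1,1-disubstituted with a monosubstituted alkene to the trisubstituted 2,5-dihydrofuran, with loss of ethylene.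

**Step 16**
Reactants: 24 dihydrofuran
Product: 26 (13S,14S)-6β-acetoxy-14-hydroxy-9α,13:15,16-diepoxylabdane, via 13,14-epoxide 25 (not isolated)
Conditions: L-fructose-derived Shi ketone (30 mol %), KHSO5 (Oxone), K2CO3, Bu4NHSO4, MeCN/dimethoxymethane/aq Na2B4O7 buffer, 0 °C; then camphorsulfonic acid (10 mol %), CH2Cl2, 0 °C
Reagents that add atoms: potassium peroxymonosulfate, [K+].[O-]S(=O)(=O)OO
Why: Shi epoxidation sets the oxirane face of the trisubstituted alkene under reagent control, then acid-catalysed 5-exo opening at the tertiary oxirane carbon C13 by the 9α-hydroxyl with inversion closes the spiro-tetrahydrofuran and fixes C13 in the spatial arrangement of the target, leaving a trans C14 hydroxyl.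

**Step 17**
Reactants: 26 14-hydroxy spiro ether
Product: 27 (5S,6R,8R,9R,10S,13R)-6β-acetoxy-9α,13:15,16-diepoxylabd-14-ene (CNP0242014.1)
Conditions: Burgess reagent, toluene, 60 °C; chromatography on Et3N-deactivated silica
Reagents that add atoms: none
Why: Burgess dehydration (syn Ei elimination of the sulfamate ester); C13 is quaternary, so the only β-hydrogens are on C15 and the enol ether C14=C15 is the only alkene that can form.

**Compound list**

1 | 2,4,4-trimethylcyclohex-2-en-1-one | CC1=CC(C)(C)CCC1=O | starting material
2 | 2,4,4-trimethyl-7-(trimethylsilyl)cyclohept-2-en-1-one | CC1=CC(C)(C)CCC([Si](C)(C)C)C1=O | intermediate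
3 | 2,4,4-trimethylcyclohept-2-en-1-one | CC1=CC(C)(C)CCCC1=O | intermediate
4 | 3-bromo-1,1-dimethoxypropane (3-bromopropanal dimethyl acetal) | COC(CCBr)OC | starting material
5 | (3,3-dimethoxypropyl)zinc bromide | COC(OC)CC[Zn]Br | intermediate
6 | (3,3-dimethoxypropyl)[(trimethylsilyl)methyl]zinc | COC(OC)CC[Zn]C[Si](C)(C)C | intermediate
7 | (S)-1-(3,3-dimethoxypropyl)-2,4,4-trimethylcyclohept-2-en-1-ol | COC(OC)CC[C@@]1(O)CCCC(C)(C)C=C1C | intermediate
8 | {[(1S)-1-(3,3-dimethoxypropyl)-2,4,4-trimethylcyclohept-2-en-1-yl]oxy}trimethylsilane | COC(OC)CC[C@@]1(O[Si](C)(C)C)CCCC(C)(C)C=C1C | intermediate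
9 | O-methyl oxocarbenium ion at the tether terminus (C6) of 8 | C[O+]=CCC[C@@]1(O[Si](C)(C)C)CCCC(C)(C)C=C1C | intermediate
10 | bridged bicyclo[4.3.1]decyl cation (charge on C10, silyloxy on bridgehead C9, methoxy on C6) | COC1CC[C@@]2(O[Si](C)(C)C)CCCC(C)(C)[C@@H]1[C+]2C | intermediate
11 | (4aR,8aS)-4-methoxy-5,5,8a-trimethyloctahydronaphthalen-1(2H)-one, cis-fused, C4 (labdane C6) epimers | COC1CCC(=O)[C@@]2(C)CCCC(C)(C)[C@@H]12 | intermediate
12 | (4aR,8aS)-4-methoxy-2,5,5,8a-tetramethyloctahydronaphthalen-1(2H)-one, cis-fused, epimers at C2 and C4 | COC1CC(C)C(=O)[C@@]2(C)CCCC(C)(C)[C@@H]12 | intermediate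
13 | (4aR,8aS)-4-hydroxy-2,5,5,8a-tetramethyloctahydronaphthalen-1(2H)-one, cis-fused, epimers at C2 and C4 | OC1CC(C)C(=O)[C@@]2(C)CCCC(C)(C)[C@@H]12 | intermediate
14 | (4aR,8aS)-2,5,5,8a-tetramethylhexahydronaphthalene-1,4(2H,4aH)-dione, cis-fused, C2 epimers | O=C1CC(C)C(=O)[C@@]2(C)CCCC(C)(C)[C@@H]12 | intermediate
15 | (2R,4aS,8aS)-2,5,5,8a-tetramethylhexahydronaphthalene-1,4(2H,4aH)-dione, trans-fused | O=C1C[C@@H](C)C(=O)[C@@]2(C)CCCC(C)(C)[C@H]12 | intermediate
16 | (2R,4R,4aS,8aS)-4-hydroxy-2,5,5,8a-tetramethyloctahydronaphthalen-1(2H)-one (6β-hydroxy-9-ketone) | O[C@@H]1C[C@@H](C)C(=O)[C@@]2(C)CCCC(C)(C)[C@H]12 | intermediate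
17 | (1R,3R,4aS,8aS)-3,4a,8,8-tetramethyl-4-methylidenedecahydronaphthalen-1-ol | O[C@@H]1C[C@@H](C)C(=C)[C@@]2(C)CCCC(C)(C)[C@H]12 | intermediate
18 | spiro-oxirane of 17, oxirane oxygen α on C9, CH2 β (5S,6R,8R,9R,10S) | O[C@@H]1C[C@@H](C)[C@]3(CO3)[C@@]2(C)CCCC(C)(C)[C@H]12 | intermediate
19 | 2-methylprop-2-en-1-ol | C=C(C)CO | starting material
20 | dilithio dianion of 19 (lithium 2-(lithiomethyl)prop-2-en-1-olate) | [Li]CC(=C)CO[Li] | intermediate
21 | triol: trans-decalin with 6β-OH, 9α-OH and 9β-CH2CH2C(=CH2)CH2OH (5S,6R,8R,9R,10S) | O[C@@H]1C[C@@H](C)[C@](O)(CCC(=C)CO)[C@@]2(C)CCCC(C)(C)[C@H]12 | intermediate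
22 | allyl ether of the primary hydroxyl of 21 | O[C@@H]1C[C@@H](C)[C@](O)(CCC(=C)COCC=C)[C@@]2(C)CCCC(C)(C)[C@H]12 | intermediate
23 | 6β-acetate of 22 | CC(=O)O[C@@H]1C[C@@H](C)[C@](O)(CCC(=C)COCC=C)[C@@]2(C)CCCC(C)(C)[C@H]12 | intermediate
24 | 6β-acetoxy-9α-hydroxy-9β-[2-(2,5-dihydrofuran-3-yl)ethyl] trans-decalin (5S,6R,8R,9R,10S) | CC(=O)O[C@@H]1C[C@@H](C)[C@](O)(CCC3=CCOC3)[C@@]2(C)CCCC(C)(C)[C@H]12 | intermediate
25 | (13R,14S)-13,14-epoxide of 24 | CC(=O)O[C@@H]1C[C@@H](C)[C@](O)(CC[C@@]34COC[C@@H]3O4)[C@@]2(C)CCCC(C)(C)[C@H]12 | intermediate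
26 | (13S,14S)-6β-acetoxy-14-hydroxy-9α,13:15,16-diepoxylabdane (13S by CIP only; same spatial arrangement at C13 as the target) | CC(=O)O[C@@H]1C[C@@H](C)[C@]2(CC[C@]3([C@@H](O)COC3)O2)[C@@]2(C)CCCC(C)(C)[C@H]12 | intermediate
27 | (5S,6R,8R,9R,10S,13R)-6β-acetoxy-9α,13:15,16-diepoxylabd-14-ene | CC(=O)O[C@@H]1C[C@@H](C)[C@]2(CC[C@]3(C=COC3)O2)[C@@]2(C)CCCC(C)(C)[C@H]12 | target

**Step count**

Total: 17 steps. Longest linear sequence: 16 steps (steps 1 and 3–17; step 2 is a one-step branch).

**Steps most likely to fail**

Step 5 (key step). The bridged cation may relax by shift of the C9–C8 bond, contracting the new ring instead of the seven-membered one, or by proton loss from the C10 methyl instead of the pinacol shift. The fallback makes ring A by a stepwise ring contraction of known type, in which the migrating bond is fixed by antiperiplanarity to an oxirane C–O bond; it sets out from 3 and returns at 15. The titanium-catalysed addition of 6 to 3 with the enantiomeric ligand would give (R)-1-(3,3-dimethoxypropyl)-2,4,4-trimethylcyclohept-2-en-1-ol F1; the antipode is needed because this route delivers C1 to the C10 face anti to the oxirane oxygen. Hydroxyl-directed epoxidation (VO(acac)2, tBuOOH) would give the syn-epoxy alcohol F2. ZnBr2 in CH2Cl2, chelating hydroxyl and oxirane oxygen, should trigger the semipinacol shift of ring carbon C1 onto C10 (ring contraction of a cyclic 2,3-epoxy alcohol) to the β-hydroxy ketone F3 with six-membered ring A and quaternary C10. Dess–Martin oxidation would give the 1,3-diketone F4, and LDA/MeI the C8-methylated diketone F5. Aqueous trifluoroacetic acid would unmask the keto aldehyde F6. SmI2 in THF/tBuOH should close ring B by ketyl pinacol coupling of the aldehyde with the C5 ketone to the diol F7. TsOH in toluene (pinacol rearrangement: ionisation of the tertiary C5 hydroxyl, hydride shift from C6) and NaOMe equilibration would then give 15.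

Step 16. Facial discrimination by the ketone catalyst may be insufficient on a cyclic trialkyl alkene flanked by two allylic ether carbons, and a hydride shift of the oxirane under acid (Meinwald-type) may compete with attack by the hindered tertiary hydroxyl. The fallback sets out from 24 and returns at 27. N-Iodosuccinimide (NaHCO3, MeCN, −20 °C) should give iodonium-triggered 5-exo etherification by the 9α-hydroxyl at C13, with iodine delivered anti to C14, to the 14-iodo spiro ether F12; its C13 epimer would be removed by chromatography. DBU in toluene at 80 °C would then eliminate HI toward C15 (anti E2; C13 is quaternary) to give 27 directly.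

Step 3. Transfer of the functionalised alkyl group from the mixed zinc reagent to the hindered enone may be slow, and residual lithium salts or uncatalysed background addition may erode the enantioselectivity. The fallback uses a catalytic asymmetric allylation and builds the acetal afterwards; it sets out from 3 and returns at 8. Ti(OiPr)4, the BINOL enantiomer that gives the (S)-carbinol, iPrOH and tetraallylstannane would give (S)-1-allyl-2,4,4-trimethylcyclohept-2-en-1-ol F8. 1-(Trimethylsilyl)imidazole would give its trimethylsilyl ether F9. 9-BBN followed by NaBO3 would hydroborate the terminal alkene selectively to the primary alcohol F10. Dess–Martin periodinane with pyridine would give the aldehyde F11. Trimethyl orthoformate in MeOH with catalytic pyridinium p-toluenesulfonate at 0 °C would then give 8.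

**Further compounds**

F1 | step 5 | (R)-1-(3,3-dimethoxypropyl)-2,4,4-trimethylcyclohept-2-en-1-ol | COC(OC)CC[C@]1(O)CCCC(C)(C)C=C1C
F2 | step 5 | syn-2,3-epoxy alcohol of F1 (oxirane on the hydroxyl face) | COC(OC)CC[C@]1(O)CCCC(C)(C)[C@H]2O[C@@]12C
F3 | step 5 | 1-[2-hydroxy-1,3,3-trimethylcyclohexyl]-4,4-dimethoxybutan-1-one (ring-contracted β-hydroxy ketone, quaternary C10 as in the target series) | COC(OC)CCC(=O)[C@@]1(C)CCCC(C)(C)[C@H]1O
F4 | step 5 | 2-(4,4-dimethoxybutanoyl)-2,6,6-trimethylcyclohexan-1-one | COC(OC)CCC(=O)[C@@]1(C)CCCC(C)(C)C1=O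
F5 | step 5 | 2-(4,4-dimethoxy-2-methylbutanoyl)-2,6,6-trimethylcyclohexan-1-one (C8 epimers) | COC(OC)CC(C)C(=O)[C@@]1(C)CCCC(C)(C)C1=O
F6 | step 5 | 3-methyl-4-oxo-4-(1,3,3-trimethyl-2-oxocyclohexyl)butanal (C8 epimers) | O=CCC(C)C(=O)[C@@]1(C)CCCC(C)(C)C1=O
F7 | step 5 | 4,4a-dihydroxy-2,5,5,8a-tetramethyloctahydronaphthalen-1(2H)-one (5,6-diol; C5, C6 and C8 not defined) | OC1CC(C)C(=O)[C@@]2(C)CCCC(C)(C)C12O
F8 | step 3 | (S)-1-allyl-2,4,4-trimethylcyclohept-2-en-1-ol | C=CC[C@@]1(O)CCCC(C)(C)C=C1C
F9 | step 3 | trimethylsilyl ether of F8 | C=CC[C@@]1(O[Si](C)(C)C)CCCC(C)(C)C=C1C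
F10 | step 3 | 3-[(1S)-2,4,4-trimethyl-1-(trimethylsilyloxy)cyclohept-2-en-1-yl]propan-1-ol | OCCC[C@@]1(O[Si](C)(C)C)CCCC(C)(C)C=C1C
F11 | step 3 | 3-[(1S)-2,4,4-trimethyl-1-(trimethylsilyloxy)cyclohept-2-en-1-yl]propanal | O=CCC[C@@]1(O[Si](C)(C)C)CCCC(C)(C)C=C1C
F12 | step 16 | 6β-acetoxy-14-iodo-9α,13:15,16-diepoxylabdane (iodine trans to the C13–O bond) | CC(=O)O[C@@H]1C[C@@H](C)[C@]2(CC[C@]3([C@@H](I)COC3)O2)[C@@]2(C)CCCC(C)(C)[C@H]12
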